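The numbers in the tables were generated by integration with constants of no real substance; noise was put on by code.

The vessel is closed and stirred at constant volume, and what it holds at any moment is the balance of target made against target lost.

| setting | larch | cedar | oak | alpha | theta | eta | epsilon |
|---|---|---|---|---|---|---|---|
| starting material | 0.026 M | 0.026 M | 0.013 M | 0.026 M | 0.026 M | 0.026 M | 0.026 M |
| reagent | 0.0065 M | 0.0097 M | 0.013 M | 0.0130 M | 0.0130 M | 0.0130 M | 0.0130 M |
| temperature | −20 °C | 13 °C | −20 °C | −5 °C | −35 °C |  | 25 °C |
| remark | run made earlier | run made earlier | run made earlier |  |  | at −35 °C until 80 s, from then on at 25 °C |  |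
| time |  |  |  | 2.5 min | 2.5 min | 2.5 min | 2.5 min |

larch run (percent of the starting material charged)

| time / min | target / % |
|---|---|
| 0.417 | 4.7 |
| 0.667 | 6.6 |
| 1.00 | 6.3 |
| 2.00 | 10.6 |
| 3.00 | 10.2 |
| 5.00 | 13.0 |

cedar run (percent of the starting material charged)

| time / s | target / % |
|---|---|
| 10.0 | 11.9 |
| 12.0 | 11.2 |
| 20.0 | 10.8 |
| 40.0 | 5.5 |
| 60.0 | 4.9 |

oak run (percent of the starting material charged)

| time / min | target / % |
|---|---|
| 0.417 | 8.5 |
| 0.833 | 13.2 |
| 1.33 | 18.1 |
| 3.00 | 29.1 |
| 5.00 | 33.9 |

(standard deviation of a reading: 1 percentage point)

- a reading or a percentage of target counts all its forms, free or not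

- the flask with the highest amount of target, in percent of the starting material charged ("all alike" if they lie within 1.5 percentage points) (alpha / theta / eta / epsilon / all alike)
- final target, as a percentage of the starting material charged, in alpha
- final target, as a percentage of the starting material charged, in theta
- final target, as a percentage of the starting material charged, in eta
- final target, as a percentage of the starting material charged, in epsilon

**What do the cold runs say?** In larch and oak, both at −20 °C, c_target is still climbing at the last reading, to 13.0 % and 33.9 %. Whatever loses target is slow there.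

**And cedar?** At 13 °C the picture turns over: c_target falls from 11.9 % at 10.0 s to 4.9 % at 60.0 s. Treat that fall as an exponential and put the ratio of the two readings under a logarithm. This gives 56.4 s, the apparent first-order lifetime of target, the time in which c_target drops by a factor e. A flask is then read by counting lifetimes: divide the time spent warm by this number, and what survives is the exponential of minus that count.

**Two noisy points, and at the wrong temperature?** Yes. It is a reading, with a scatter of 1 percentage point on a last value of 4.9 %. It also belongs to 13 °C, while eta and epsilon end at 25 °C. So a count made with this number is a rough estimate.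

**What does the forecast say?** It names alpha as the richest flask, with 15 % there (10 % to 21 %), 11 % in theta (8 % to 14 %), 1 % in eta (0 % to 4 %) and 0.3 % in epsilon (0 % to 2.5 %). On eta its ground is that “the warm stage destroys what was made”.

**Count eta for me.** This reckoning is my own. Scaling the forecast's theta figure down to the change at 80 s puts about 5.87 % in eta at that moment. The warm stage lasts 70.0 s, which is longer than the lifetime, and comes to 1.24 lifetimes. That leaves 1.70 %, above the forecast's 1 % but inside its range.

The flasks give 18.4 % in alpha, 9.48 % in theta, 1.99 % in eta and 1.40 % in epsilon, so alpha holds most.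

    reagent ⇌ dormant form (K = 33.0, k = 0.0800 s⁻¹, Ea = 72.0 kJ mol⁻¹, ΔH = 2.00 kJ mol⁻¹)
    starting material + reagent ⇌ target (K = 34.0 M⁻¹, k = 9.50 M⁻¹ s⁻¹, Ea = 49.0 kJ mol⁻¹, ΔH = −35.0 kJ mol⁻¹)
    starting material + reagent ⇌ isomer of the product (K = 200 M⁻¹, k = 5.60 M⁻¹ s⁻¹, Ea = 47.0 kJ mol⁻¹, ΔH = −34.0 kJ mol⁻¹)
    crystals ⇌ target, rate k4*(cs4 - [target]) while solid is left; crystals form when [target] > cs4 (solubility = 9.90 mM, k = 8.80 s⁻¹)
    (constants at 25 °C)

Eta stood at 5.75 % of target at the change of temperature, and 1.24 lifetimes take that to 1.66 %, against 1.99 % in the flask. In epsilon the loss is target returning to starting material and reagent, the largest single effect: with that back reaction taken away, target ends at 36.7 % instead of 1.40 %. Epsilon is the second count: cedar's first reading, standing in for its early peak, with 2.48 lifetimes gives 0.992 %, and the flask holds 1.40 %.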